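The solid substrate is the feed of these flasks, and you follow its rate here: how many moles per litre go into solution each hour. I take it that c_intermediate is fed from what has dissolved.

| flask | solid substrate | remark | time |
|---|---|---|---|
| gamma | 0.23 M | run made earlier |  |
| theta | 0.64 M | run made earlier |  |
| eta | 1.6 M | run made earlier |  |
| south | 0.30 M |  | 2.5 d |
| north-west | 0.40 M |  | 2.5 d |
| north-east | 0.60 M |  | 2.5 d |
| south-west | 1.0 M |  | 2.5 d |
| south-east | 1.5 M |  | 2.5 d |

| run | time / h | intermediate / % | target / % | solid substrate / % |
|---|---|---|---|---|
| gamma | 4.00 | 0.3 | 0.1 | 88.2 |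
| gamma | 10.0 | 2.1 | 0.3 | 72.1 |
| gamma | 20.0 | 5.0 | 1.5 | 46.1 |
| gamma | 30.0 | 8.5 | 4.0 | 22.1 |
| gamma | 40.0 | 12.5 | 7.3 | 0 |
| theta | 8.00 | 1.0 | 1.2 | 92.1 |
| theta | 15.0 | 0.7 | 1.5 | 84.3 |
| theta | 25.0 | 1.7 | 1.4 | 76.6 |
| theta | 30.0 | 2.8 | 1.4 | 72.6 |
| theta | 40.0 | 4.2 | 2.4 | 63.6 |
| eta | 8.00 | 0 | 0.9 | 95.9 |
| eta | 15.0 | 0.4 | 0.5 | 94.8 |
| eta | 25.0 | 0 | 0.7 | 90.9 |
| eta | 30.0 | 0.9 | 0.5 | 88.9 |
| eta | 40.0 | 2.1 | 0.4 | 85.4 |

(scatter of a reading: 0.5 percentage points)

- given per volume of solution although it is solid: solid substrate
- at the start none of the solid substrate is in solution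
- "hardly changes" means that all values lie within two and a half points (for a concentration: within two and a half percent of the largest)

- [intermediate] at the end for south, north-west, north-east, south-west, south-east, in this order
- how the row runs (falls all the way / falls, then rises / hardly changes / rises all the way / rises, then falls)

In the gamma run the readings have the solid going in over the first 10.0 h at

r_start = 0.00642 M/h

and from then until 30.0 h at

r_mid = 0.00575 M/h,

which is a factor 0.896 of the start.

The charge is not what slows it. After 30.0 h, the readings have eta with a factor 0.991 of what gamma has dissolved, from a charge 6.96 times larger, so I read the rate as zero order in the solid. I read the slowing as the solution filling, like a tank nearing its level.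

Carrying that fall on in a straight line to the middle of the stretch from 40.0 h to 2.5 d gives

r_late = 0.00442 M/h,

a factor 0.688 of the start. Adding that stretch to what theta has dissolved by 40.0 h gives the dissolving allowance, my estimate of the amount a flask with solid left has taken into solution by the end:

allowance = 0.321 M

North-west holds more than this, so it and the richer flasks should share one feed and one c_intermediate. South holds less: its solid lasts about 55.2 h, so I expect south slightly lower and a flat row.

The forecast gives 0.048 M for south and 0.049 M for south-east, hardly changes, holding that “the chemistry depends only on what has dissolved”.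

The flasks give 0.0452 M, 0.0462 M, 0.0462 M, 0.0463 M and 0.0463 M: hardly changes.

    starting material → intermediate (k = 2.50 × 10⁻⁴ /min)
    intermediate ⇌ target (K = 2.30, k = 8.40 × 10⁻⁴ /min)
    intermediate ⇌ isomer of the product A (K = 68.0, k = 1.60 × 10⁻⁴ /min)
    intermediate → decomposed reagent (k = 1.60 × 10⁻⁴ /min)
    solid substrate ⇌ starting material, rate k5*(cs5 - [starting material]) while solid is left; crystals form when [starting material] > cs5 (solubility = 0.700 M, k = 1.60 × 10⁻⁴ /min)
    target ⇌ isomer of the product B (K = 0.730, k = 2.70 × 10⁻⁴ /min)

The allowance leaves 46.5% of the north-east solid at 2.5 d, and that flask holds 45.3%; for south-east it leaves 78.6%, and that flask holds 78.1%. In south, intermediate and target relax towards each other, by their own step alone and both ways together, with a half-life of 0.399 d, shorter than the run of 2.5 d. At the end of south, intermediate stands at 15.1% of the charge, target at 12.5% and starting material at 61.3%.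

The readings stem from a simulated flask on assumed constants, noise included.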